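**Assumption:** the drawn isomer is the (2S,3R,4R)-oxolane (7S,8R,8′R in lignan numbering), and 3-(3,4,5-trimethoxyphenyl)propanoic acid and (S)-4-benzyl-1,3-oxazolidin-2-one are bought.

## Retrosynthetic overview

1. Target ⇒ C2-symmetric (2R,3R)-2,3-bis(3,4,5-trimethoxybenzyl)butane-1,4-diol. The C2–O1 bond is made last, by benzylic C–H dehydrogenation to a quinone-methide-type cation and 5-exo capture by the 1,4-related hydroxyl; this closes the only new ring (the oxolane) and sets C2.
2. Diol ⇒ bis(N-acyloxazolidinone) of (2R,3R)-dibenzylsuccinic acid, by hydride cleavage of both auxiliaries.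
3. Bis-imide ⇒ two molecules of one N-(3-arylpropanoyl)oxazolidinone. The β–β′ (C8–C8′) bond is made by one-electron oxidative enolate dimerisation, which sets C3 and C4 under auxiliary control.
4. Imide ⇒ 3-(3,4,5-trimethoxyphenyl)propanoic acid + (S)-4-benzyloxazolidinone.

## Route

Step 1
Reactants: 1 3-(3,4,5-trimethoxyphenyl)propanoic acid; 2 (S)-4-benzyl-1,3-oxazolidin-2-one
Product: 4 (4S)-4-benzyl-3-[3-(3,4,5-trimethoxyphenyl)propanoyl]-1,3-oxazolidin-2-one, via mixed pivalic anhydride 3 (not isolated)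
Conditions: PivCl, Et3N, THF, −20 °C; then LiCl, 2, −20 °C → rt
Reagents that add atoms: none
Why: Mixed-anhydride N-acylation of the LiCl-activated oxazolidinone (Evans auxiliary loading) is routine for hydrocinnamic acids and creates no stereocentre.

Step 2
Reactants: 4 (4S)-4-benzyl-3-[3-(3,4,5-trimethoxyphenyl)propanoyl]-1,3-oxazolidin-2-one (two molecules)
Product: 6 (4S,4′S)-3,3′-[(2R,3R)-2,3-bis(3,4,5-trimethoxybenzyl)butanedioyl]bis(4-benzyl-1,3-oxazolidin-2-one), via lithium Z-enolate 5 (not isolated)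
Conditions: LiN(iPr)2 (LDA), THF, −78 °C; then CuCl2, DMF, −78 °C → rt
Reagents that add atoms: none
Why: Oxidative enolate homocoupling, in which divalent copper oxidises the chelated Z-lithium enolate by one electron and two C6C3 units join β–β′ as in lignan biosynthesis; each unit reacts on the face opposite the 4-benzyl group of the auxiliary, as in an Evans alkylation, so both new centres are R (the future C3 and C4), and the minor R,S diastereomer is removed by chromatography or crystallisation.

Step 3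
Reactants: 6 (4S,4′S)-3,3′-[(2R,3R)-2,3-bis(3,4,5-trimethoxybenzyl)butanedioyl]bis(4-benzyl-1,3-oxazolidin-2-one)
Product: 7 (2R,3R)-2,3-bis(3,4,5-trimethoxybenzyl)butane-1,4-diol
Conditions: LiBH4, THF, MeOH (4 equiv), 0 °C → rt
Reagents that add atoms: none
Why: Reductive cleavage of N-acyloxazolidinones by LiBH4 (hydride attack at the exocyclic carbonyl) turns both imides into CH2OH without touching the α-stereocentres or the aryl methyl ethers; any lactone formed on the way is reduced to the same diol, and auxiliary 2 is recovered.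

Step 4
Reactants: 7 (2R,3R)-2,3-bis(3,4,5-trimethoxybenzyl)butane-1,4-diol
Product: 9 [(2S,3R,4R)-4-(3,4,5-trimethoxybenzyl)-2-(3,4,5-trimethoxyphenyl)oxolan-3-yl]methanol (target CNP0321241.1), via benzylic cation 8 (not isolated)
Conditions: DDQ (1.0 equiv, slow addition), CH2Cl2/AcOH 9:1, 0 °C → rt
Reagents that add atoms: none
Why: DDQ benzylic dehydrogenation followed by intramolecular oxa-1,6-type addition (dehydrogenative cycloetherification): hydride loss from one of the two homotopic ArCH2 groups gives the para-methoxy-stabilised cation (the O-methyl counterpart of the biosynthetic quinone methide), the 1,4-related CH2OH closes the oxolane 5-exo, and C2 is set S (aryl trans to the neighbouring CH2OH) under substrate control, because the all-cis alternative is strongly disfavoured and the benzylic ether can equilibrate under the mildly acidic conditions.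

## Compound list

1 | 3-(3,4,5-trimethoxyphenyl)propanoic acid | COc1cc(CCC(=O)O)cc(OC)c1OC | starting material
2 | (S)-4-benzyl-1,3-oxazolidin-2-one | O=C1N[C@@H](Cc2ccccc2)CO1 | starting material
3 | 2,2-dimethylpropanoic 3-(3,4,5-trimethoxyphenyl)propanoic anhydride (mixed pivalic anhydride) | COc1cc(CCC(=O)OC(=O)C(C)(C)C)cc(OC)c1OC | intermediate
4 | (4S)-4-benzyl-3-[3-(3,4,5-trimethoxyphenyl)propanoyl]-1,3-oxazolidin-2-one | COc1cc(CCC(=O)N2[C@@H](Cc3ccccc3)COC2=O)cc(OC)c1OC | intermediate
5 | lithium Z-enolate of 4 | COc1cc(C/C=C(\O[Li])N2[C@@H](Cc3ccccc3)COC2=O)cc(OC)c1OC | intermediate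
6 | (4S,4′S)-3,3′-[(2R,3R)-2,3-bis(3,4,5-trimethoxybenzyl)butanedioyl]bis(4-benzyl-1,3-oxazolidin-2-one) | COc1cc(C[C@@H](C(=O)N2[C@@H](Cc3ccccc3)COC2=O)[C@@H](Cc2cc(OC)c(OC)c(OC)c2)C(=O)N2[C@@H](Cc3ccccc3)COC2=O)cc(OC)c1OC | intermediate
7 | (2R,3R)-2,3-bis(3,4,5-trimethoxybenzyl)butane-1,4-diol | COc1cc(C[C@@H](CO)[C@@H](Cc2cc(OC)c(OC)c(OC)c2)CO)cc(OC)c1OC | intermediate
8 | benzylic cation from hydride loss at one ArCH2 of 7 (O-methyl quinone methide type) | COc1cc([CH+][C@@H](CO)[C@@H](Cc2cc(OC)c(OC)c(OC)c2)CO)cc(OC)c1OC | intermediate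
9 | [(2S,3R,4R)-4-(3,4,5-trimethoxybenzyl)-2-(3,4,5-trimethoxyphenyl)oxolan-3-yl]methanol | COc1cc(C[C@H]2CO[C@H](c3cc(OC)c(OC)c(OC)c3)[C@H]2CO)cc(OC)c1OC | target

## Step count and risks

Total step count: 4. Longest linear sequence: 4 (1 → 4 → 6 → 7 → 9).

**Most likely to fail, in order:**

**1. Step 4 (dehydrogenative cyclisation).**
- A 3,4,5-trimethoxybenzyl C–H is harder to oxidise than a para-hydroxy or 3,4-dioxygenated one.
- Product 9 still carries a second ArCH2 beside a free CH2OH, so a second cyclisation to the furofuran competes statistically. The expected ceiling is about 50 % per pass, with 7 recovered and recycled.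
- Fallback: set out from diol 7 and do not try to stop halfway. Oxidise exhaustively (DDQ, 2.5 equiv, AcOH/CH2Cl2, 40 °C) through both cations to the furofuran (1S,3aR,4S,6aR)-1,4-bis(3,4,5-trimethoxyphenyl)tetrahydro-1H,3H-furo[3,4-c]furan F1. Then open one of its two homotopic benzylic C–O bonds by hydrogenolysis (H2, 1 atm, Pd/C, EtOH/AcOH, stopped after one equivalent of hydrogen), which is the biosynthetic furofuran-to-oxolane order. This comes back to the route at target 9; over-reduced material is diol 7 and is recycled.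

**2. Step 2 (oxidative homocoupling).**
- Moderate diastereoselectivity, competing α-chlorination and proton return can hold the yield near 50 %.
- Fallback: set out from imide 4 and build the C8–C8′ bond by polar alkylation instead.
  - NaN(SiMe3)2, THF, −78 °C, then tert-butyl bromoacetate gives tert-butyl (3R)-4-[(4S)-4-benzyl-2-oxo-1,3-oxazolidin-3-yl]-4-oxo-3-(3,4,5-trimethoxybenzyl)butanoate F2 (Evans alkylation).
  - LiBH4 cleaves the imide to tert-butyl (3R)-4-hydroxy-3-(3,4,5-trimethoxybenzyl)butanoate F3.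
  - TFA in CH2Cl2 closes F3 to (4R)-4-(3,4,5-trimethoxybenzyl)dihydrofuran-2(3H)-one F4.
  - LiN(iPr)2 then 3,4,5-trimethoxybenzyl bromide alkylates anti to the existing benzyl group to give (3R,4R)-3,4-bis(3,4,5-trimethoxybenzyl)dihydrofuran-2(3H)-one F5.
  - LiAlH4 in THF reduces F5 to diol 7, where the fallback rejoins the route (it replaces steps 2 and 3).

**3. Step 3 (hydride cleavage of the hindered bis-imide).**
- Attack at the ring carbonyl or incomplete reduction is possible next to the two fully substituted α-carbons.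
- Fallback: set out from bis-imide 6 and separate cleavage from reduction. LiOH/H2O2 in THF/H2O at 0 °C (hydroperoxide attacks only the exocyclic carbonyl) gives (2R,3R)-2,3-bis(3,4,5-trimethoxybenzyl)butanedioic acid F6. LiAlH4 in THF at reflux then reduces F6 to diol 7, where it rejoins the route.

## Further compounds

F1 | step 4 | (1S,3aR,4S,6aR)-1,4-bis(3,4,5-trimethoxyphenyl)tetrahydro-1H,3H-furo[3,4-c]furan | COc1cc([C@H]2OC[C@H]3[C@@H]2CO[C@@H]3c2cc(OC)c(OC)c(OC)c2)cc(OC)c1OC
F2 | step 2 | tert-butyl (3R)-4-[(4S)-4-benzyl-2-oxo-1,3-oxazolidin-3-yl]-4-oxo-3-(3,4,5-trimethoxybenzyl)butanoate | COc1cc(C[C@H](CC(=O)OC(C)(C)C)C(=O)N2[C@@H](Cc3ccccc3)COC2=O)cc(OC)c1OC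
F3 | step 2 | tert-butyl (3R)-4-hydroxy-3-(3,4,5-trimethoxybenzyl)butanoate | COc1cc(C[C@H](CC(=O)OC(C)(C)C)CO)cc(OC)c1OC
F4 | step 2 | (4R)-4-(3,4,5-trimethoxybenzyl)dihydrofuran-2(3H)-one | COc1cc(C[C@H]2COC(=O)C2)cc(OC)c1OC
F5 | step 2 | (3R,4R)-3,4-bis(3,4,5-trimethoxybenzyl)dihydrofuran-2(3H)-one | COc1cc(C[C@H]2COC(=O)[C@@H]2Cc2cc(OC)c(OC)c(OC)c2)cc(OC)c1OC
F6 | step 3 | (2R,3R)-2,3-bis(3,4,5-trimethoxybenzyl)butanedioic acid | COc1cc(C[C@@H](C(=O)O)[C@@H](Cc2cc(OC)c(OC)c(OC)c2)C(=O)O)cc(OC)c1OC
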